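**Retrosynthetic overview** (locants: C6 = lactone carbinol, C7 = ring-fusion CH, C8 = angelate carbinol, C4 = CH(CH2OH), C1=C10 = ring alkene)
1. Target 19 ⇐ silyl ether 18 ⇐ triene lactone 17 by ring-closing metathesis at C1=C10; the ten-membered ring is formed last.
2. 17 ⇐ aldehyde 5 + allylboronate 15 by chiral Brønsted acid catalysed allylboration–lactonisation (C6–C7 bond, C6 and C7); the lactone ring is formed first.
3. 15 ⇐ ynoate 13 by syn-hydroalumination and CH2Bpin trapping; 13 ⇐ alcohol 10 + angelic acid 11; 10 ⇐ ynal 7 + boronate 8 by phosphoric acid catalysed allylboration (C8).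
4. 5 ⇐ hex-5-enal 1 by prolinol ether catalysed α-hydroxymethylation (C4), silylation and one-carbon homologation.

Assumption: 1, 6, 8, 11, 2-(iodomethyl)pinacolborane and both enantiomers of each catalyst are purchased; the target SMILES is read as (3aS,4R,10R,11aR) with a 6E ring alkene and a Z (angelate) ester.

**Step 1**
Reactants: 1 hex-5-enal
Product: 2 (2S)-2-(hydroxymethyl)hex-5-enal
Conditions: 37% aq. HCHO (3 equiv), (R)-α,α-diphenylprolinol TMS ether (20 mol%), pH 7 phosphate buffer, toluene, rt, 36 h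
Reagents that add atoms: formaldehyde, C=O
Why: Enamine catalysis (organocatalytic α-hydroxymethylation, a cross-aldol with formaldehyde): the E-enamine of 1 is shielded on one face by the CPh2OTMS group of the (R)-catalyst, so formaldehyde adds to the open face and sets the first stereocenter (C4) as S.

**Step 2**
Reactants: 2 (2S)-2-(hydroxymethyl)hex-5-enal
Product: 3 (2S)-2-({[tert-butyl(diphenyl)silyl]oxy}methyl)hex-5-enal
Conditions: TBDPSCl (1.1 equiv), imidazole (2 equiv), CH2Cl2, 0 °C, 1 h
Reagents that add atoms: tert-butyl(chloro)diphenylsilane, CC(C)(C)[Si](Cl)(c1ccccc1)c1ccccc1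
Why: Silyl ether formation at 0 °C under weakly basic conditions caps the primary alcohol before the β-hydroxy aldehyde can dehydrate or epimerise, and the stereocenter is untouched.

**Step 3**
Reactants: 3 (2S)-2-({[tert-butyl(diphenyl)silyl]oxy}methyl)hex-5-enal
Product: 5 (3R)-3-({[tert-butyl(diphenyl)silyl]oxy}methyl)hept-6-enal, via methyl enol ether 4 (not isolated)
Conditions: MeOCH2PPh3Cl (1.5 equiv), KHMDS (1.4 equiv), THF, −78 → 0 °C; then 2 M aq. HCl, THF, rt, 3 h
Reagents that add atoms: (methoxymethyl)triphenylphosphonium chloride, COC[P+](c1ccccc1)(c1ccccc1)c1ccccc1.[Cl-]; water, O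
Why: Wittig methoxymethylenation followed by acid hydrolysis of the enol ether (one-carbon homologation) moves the stereocenter from the α- to the non-epimerisable β-position, the ylide being added at −78 °C to avoid α-epimerisation and the TBDPS ether surviving aqueous HCl (the descriptor becomes R only through CIP priorities).

**Step 4**
Reactants: 6 methyl 4-hydroxybut-2-ynoate
Product: 7 methyl 4-oxobut-2-ynoate
Conditions: Dess–Martin periodinane (1.2 equiv), CH2Cl2, 0 °C → rt, 1 h; filtered and used as a solution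
Reagents that add atoms: none
Why: Dess–Martin oxidation of the propargylic alcohol under neutral conditions gives the electron-poor ynal, which is used at once because it is volatile and reactive.

**Step 5**
Reactants: 7 methyl 4-oxobut-2-ynoate; 8 methyl 2-[(4,4,5,5-tetramethyl-1,3,2-dioxaborolan-2-yl)methyl]prop-2-enoate
Product: 10 dimethyl (4R)-4-hydroxy-2-methylidenehept-5-ynedioate, via O-pinacolboryl ether 9 (not isolated)
Conditions: (R)-TRIP phosphoric acid (5 mol%), 4 Å MS, toluene, −40 °C, 24 h; aq. NaHCO3 work-up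
Reagents that add atoms: none
Why: Chiral phosphoric acid catalysed allylboration through a chair transition state in which the acid hydrogen-bonds a pinacol oxygen and the phosphoryl oxygen holds the formyl C–H, so that (R)-TRIP directs allyl transfer to the Re face of 7 and sets C8 as R while the ester-deactivated boronate shows little background reaction at −40 °C.

**Step 6**
Reactants: 10 dimethyl (4R)-4-hydroxy-2-methylidenehept-5-ynedioate; 11 angelic acid [(2Z)-2-methylbut-2-enoic acid]
Product: 13 dimethyl (4R)-2-methylidene-4-{[(2Z)-2-methylbut-2-enoyl]oxy}hept-5-ynedioate, via mixed anhydride 12 (not isolated)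
Conditions: 11 (1.5 equiv), 2,4,6-Cl3C6H2COCl (1.5 equiv), Et3N (2 equiv), toluene, rt, 2 h; then 10, toluene, 50 °C, 12 h (no DMAP)
Reagents that add atoms: none
Why: Yamaguchi esterification through the mixed anhydride without DMAP acylates the secondary alcohol while keeping the Z geometry of the angelate, and the stereocenter is not involved.

**Step 7**
Reactants: 13 dimethyl (4R)-2-methylidene-4-{[(2Z)-2-methylbut-2-enoyl]oxy}hept-5-ynedioate
Product: 15 dimethyl (2Z,4R)-6-methylidene-4-{[(2Z)-2-methylbut-2-enoyl]oxy}-2-[(4,4,5,5-tetramethyl-1,3,2-dioxaborolan-2-yl)methyl]hept-2-enedioate, via vinylalane 14 (not isolated)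
Conditions: DIBAL-H (1.1 equiv), HMPA (2.2 equiv), THF, 0 °C; 13, −40 °C, 1 h; then ICH2Bpin (1.5 equiv), −40 °C → rt
Reagents that add atoms: 2-(iodomethyl)-4,4,5,5-tetramethyl-1,3,2-dioxaborolane, ICB1OC(C)(C)C(C)(C)O1
Why: Conjugate hydroalumination with DIBAL-H·HMPA is syn and much faster for the ynoate than for the α-substituted acrylate or the angelate, and the vinylalane alkylates the iodomethylboronate through a boron ate complex and 1,2-shift with retention, so C8 ends cis to the ester and trans to CH2Bpin.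

**Step 8**
Reactants: 5 (3R)-3-({[tert-butyl(diphenyl)silyl]oxy}methyl)hept-6-enal; 15 dimethyl (2Z,4R)-6-methylidene-4-{[(2Z)-2-methylbut-2-enoyl]oxy}-2-[(4,4,5,5-tetramethyl-1,3,2-dioxaborolan-2-yl)methyl]hept-2-enedioate
Product: 17 methyl (4R)-4-[(2R,3S)-2-[(2R)-2-({[tert-butyl(diphenyl)silyl]oxy}methyl)hex-5-en-1-yl]-4-methylidene-5-oxooxolan-3-yl]-2-methylidene-4-{[(2Z)-2-methylbut-2-enoyl]oxy}butanoate, via O-pinacolboryl hydroxy diester 16 (not isolated)
Conditions: (S)-3,3'-bis(2,4,6-triisopropylphenyl)-BINOL N-triflylphosphoramide (10 mol%), 4 Å MS, toluene, 0 °C → rt, 48 h; then TsOH·H2O (20 mol%), rt, 2 h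
Reagents that add atoms: none
Why: Proposed new method: a chiral N-triflylphosphoramide catalysed tandem allylboration–lactonisation of an ester-deactivated, γ-branched allylboronate, in which the strong chiral Brønsted acid hydrogen-bonds a pinacol oxygen (raising boron Lewis acidity) and the formyl C–H so that the chair transition state delivers C7 to the Si face of 5 (C6 = R), the γ-substituent trans to CH2B sits equatorial (6,7-anti, hence the trans-lactone) and attack occurs anti to the C9 chain with C8–H eclipsing the ester-bearing alkene (C7 = S, reinforcing the catalyst), after which acid closes the lactone with loss of methanol; the closest known reactions are the phosphoric acid catalysed allylboration of aldehydes with pinacol allylboronates and the Lewis or Brønsted acid catalysed allylboration–lactonisation of 2-alkoxycarbonyl allylboronates.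

**Step 9**
Reactants: 17 methyl (4R)-4-[(2R,3S)-2-[(2R)-2-({[tert-butyl(diphenyl)silyl]oxy}methyl)hex-5-en-1-yl]-4-methylidene-5-oxooxolan-3-yl]-2-methylidene-4-{[(2Z)-2-methylbut-2-enoyl]oxy}butanoate
Product: 18 methyl (3aS,4R,6E,10R,11aR)-10-({[tert-butyl(diphenyl)silyl]oxy}methyl)-3-methylidene-4-{[(2Z)-2-methylbut-2-enoyl]oxy}-2-oxo-2,3,3a,4,5,8,9,10,11,11a-decahydrocyclodeca[b]furan-6-carboxylate
Conditions: Hoveyda–Grubbs II (2 × 7.5 mol%), 2,6-dichloro-1,4-benzoquinone (10 mol%), toluene (1 mM), 80 °C, Ar sparge, 12 h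
Reagents that add atoms: none
Why: Ring-closing metathesis in which the ruthenium carbene forms at the monosubstituted alkene and closes onto the 2-substituted acrylate at C10 to give the ten-membered ring with the ring-cis (6E) trisubstituted enoate, whereas closure onto the α-methylene lactone would need a strained bridgehead alkene; ethene loss drives the reaction and no stereocenter changes.

**Step 10**
Reactants: 18 methyl (3aS,4R,6E,10R,11aR)-10-({[tert-butyl(diphenyl)silyl]oxy}methyl)-3-methylidene-4-{[(2Z)-2-methylbut-2-enoyl]oxy}-2-oxo-2,3,3a,4,5,8,9,10,11,11a-decahydrocyclodeca[b]furan-6-carboxylate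
Product: 19 methyl (3aS,4R,6E,10R,11aR)-10-(hydroxymethyl)-3-methylidene-4-{[(2Z)-2-methylbut-2-enoyl]oxy}-2-oxo-2,3,3a,4,5,8,9,10,11,11a-decahydrocyclodeca[b]furan-6-carboxylate (CNP0167542.1)
Conditions: HF·pyridine, pyridine/THF, 0 °C → rt
Reagents that add atoms: none
Why: Fluoride-mediated desilylation (strong Si–F bond) under mildly acidic buffered conditions frees the primary alcohol without touching the α-methylene lactone, the enoate or the angelate.

**Compound list**
1 | hex-5-enal | C=CCCCC=O | starting material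
2 | (2S)-2-(hydroxymethyl)hex-5-enal | O=C[C@H](CO)CCC=C | intermediate
3 | (2S)-2-({[tert-butyl(diphenyl)silyl]oxy}methyl)hex-5-enal | O=C[C@H](CO[Si](c1ccccc1)(c1ccccc1)C(C)(C)C)CCC=C | intermediate
4 | tert-butyl{[(2R)-2-(2-methoxyethenyl)hex-5-en-1-yl]oxy}diphenylsilane (E/Z mixture, not isolated) | COC=C[C@H](CO[Si](c1ccccc1)(c1ccccc1)C(C)(C)C)CCC=C | intermediate
5 | (3R)-3-({[tert-butyl(diphenyl)silyl]oxy}methyl)hept-6-enal | O=CC[C@H](CO[Si](c1ccccc1)(c1ccccc1)C(C)(C)C)CCC=C | intermediate
6 | methyl 4-hydroxybut-2-ynoate | COC(=O)C#CCO | starting material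
7 | methyl 4-oxobut-2-ynoate | COC(=O)C#CC=O | intermediate
8 | methyl 2-[(4,4,5,5-tetramethyl-1,3,2-dioxaborolan-2-yl)methyl]prop-2-enoate | COC(=O)C(=C)CB1OC(C)(C)C(C)(C)O1 | starting material
9 | dimethyl (4R)-2-methylidene-4-[(4,4,5,5-tetramethyl-1,3,2-dioxaborolan-2-yl)oxy]hept-5-ynedioate (not isolated) | COC(=O)C(=C)C[C@@H](OB1OC(C)(C)C(C)(C)O1)C#CC(=O)OC | intermediate
10 | dimethyl (4R)-4-hydroxy-2-methylidenehept-5-ynedioate | COC(=O)C(=C)C[C@@H](O)C#CC(=O)OC | intermediate
11 | angelic acid, (2Z)-2-methylbut-2-enoic acid | C/C=C(/C)C(=O)O | starting material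
12 | (2Z)-2-methylbut-2-enoic 2,4,6-trichlorobenzoic anhydride (not isolated) | C/C=C(/C)C(=O)OC(=O)c1c(Cl)cc(Cl)cc1Cl | intermediate
13 | dimethyl (4R)-2-methylidene-4-{[(2Z)-2-methylbut-2-enoyl]oxy}hept-5-ynedioate | COC(=O)C(=C)C[C@@H](OC(=O)/C(C)=C\C)C#CC(=O)OC | intermediate
14 | dimethyl (2E,4R)-2-[bis(2-methylpropyl)alumanyl]-6-methylidene-4-{[(2Z)-2-methylbut-2-enoyl]oxy}hept-2-enedioate (not isolated) | COC(=O)C(=C)C[C@@H](OC(=O)/C(C)=C\C)/C=C(/[Al](CC(C)C)CC(C)C)C(=O)OC | intermediate
15 | dimethyl (2Z,4R)-6-methylidene-4-{[(2Z)-2-methylbut-2-enoyl]oxy}-2-[(4,4,5,5-tetramethyl-1,3,2-dioxaborolan-2-yl)methyl]hept-2-enedioate | COC(=O)C(=C)C[C@@H](OC(=O)/C(C)=C\C)/C=C(/CB1OC(C)(C)C(C)(C)O1)C(=O)OC | intermediate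
16 | dimethyl (4R,5S)-5-[(1R,3R)-3-({[tert-butyl(diphenyl)silyl]oxy}methyl)-1-[(4,4,5,5-tetramethyl-1,3,2-dioxaborolan-2-yl)oxy]hept-6-en-1-yl]-2,6-dimethylidene-4-{[(2Z)-2-methylbut-2-enoyl]oxy}heptanedioate (not isolated) | COC(=O)C(=C)[C@@H]([C@H](OB1OC(C)(C)C(C)(C)O1)C[C@H](CO[Si](c1ccccc1)(c1ccccc1)C(C)(C)C)CCC=C)[C@H](OC(=O)/C(C)=C\C)CC(=C)C(=O)OC | intermediate
17 | methyl (4R)-4-[(2R,3S)-2-[(2R)-2-({[tert-butyl(diphenyl)silyl]oxy}methyl)hex-5-en-1-yl]-4-methylidene-5-oxooxolan-3-yl]-2-methylidene-4-{[(2Z)-2-methylbut-2-enoyl]oxy}butanoate | C=C1C(=O)O[C@H](C[C@H](CO[Si](c2ccccc2)(c2ccccc2)C(C)(C)C)CCC=C)[C@H]1[C@H](OC(=O)/C(C)=C\C)CC(=C)C(=O)OC | intermediate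
18 | methyl (3aS,4R,6E,10R,11aR)-10-({[tert-butyl(diphenyl)silyl]oxy}methyl)-3-methylidene-4-{[(2Z)-2-methylbut-2-enoyl]oxy}-2-oxo-2,3,3a,4,5,8,9,10,11,11a-decahydrocyclodeca[b]furan-6-carboxylate | C=C1C(=O)O[C@@H]2C[C@H](CO[Si](c3ccccc3)(c3ccccc3)C(C)(C)C)CC/C=C(/C(=O)OC)C[C@@H](OC(=O)/C(C)=C\C)[C@@H]12 | intermediate
19 | methyl (3aS,4R,6E,10R,11aR)-10-(hydroxymethyl)-3-methylidene-4-{[(2Z)-2-methylbut-2-enoyl]oxy}-2-oxo-2,3,3a,4,5,8,9,10,11,11a-decahydrocyclodeca[b]furan-6-carboxylate | C=C1C(=O)O[C@@H]2C[C@H](CO)CC/C=C(/C(=O)OC)C[C@@H](OC(=O)/C(C)=C\C)[C@@H]12 | target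

**Totals and risks**
Total step count: 10. Longest linear sequence: 7 (steps 4–10).

The three steps most likely to fail:

Step 7, the hydroalumination and borylmethylation. The hydride must pick the ynoate over the acrylate, the angelate and an SN2′ loss of the propargylic ester, and the vinylalane must keep its geometry. The fallback sets out from 13 and comes back at 15. Pd(PPh3)4-catalysed syn-hydrostannation of 13 with Bu3SnH (THF, 0 °C) puts tin α to the ester and ignores acrylates and esters, giving dimethyl (2E,4R)-6-methylidene-4-{[(2Z)-2-methylbut-2-enoyl]oxy}-2-(tributylstannyl)hept-2-enedioate F1. Iododestannylation (I2, CH2Cl2, 0 °C) gives with retention dimethyl (2E,4R)-2-iodo-6-methylidene-4-{[(2Z)-2-methylbut-2-enoyl]oxy}hept-2-enedioate F2. Pd-catalysed Negishi coupling of F2 with (pinacolboryl)methylzinc iodide (THF, rt) then gives 15 with the same alkene geometry.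

Step 8, the proposed new step. The ester-deactivated, branched boronate may react too slowly, or the catalyst and the C8 stereocenter may not cooperate.

Step 9, the ring-closing metathesis. A ten-membered ring with a trisubstituted enoate may give oligomers or the wrong alkene geometry.

**Further compounds**
F1 | step 7 | dimethyl (2E,4R)-6-methylidene-4-{[(2Z)-2-methylbut-2-enoyl]oxy}-2-(tributylstannyl)hept-2-enedioate | COC(=O)C(=C)C[C@@H](OC(=O)/C(C)=C\C)/C=C(/[Sn](CCCC)(CCCC)CCCC)C(=O)OC
F2 | step 7 | dimethyl (2E,4R)-2-iodo-6-methylidene-4-{[(2Z)-2-methylbut-2-enoyl]oxy}hept-2-enedioate | COC(=O)C(=C)C[C@@H](OC(=O)/C(C)=C\C)/C=C(/I)C(=O)OC
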